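Everything rests on building ring A of half 1 (the 4'-methoxyflavone unit, joined through C8) de novo on C6 of a finished half 2 flavone (the 7-methoxy unit). A Danheiser benzannulation of a 6-(silyloxyethynyl)flavone with 3-ethoxycyclobutenone forms C8–C8a and C6–C7 in one operation and exploits the phloroglucinol pattern of that ring: C8 lies between the oxygenated carbons C8a and C7, with C5–O para, and the three oxygens emerge as free OH, silyl ether and ethyl ether. The precursor is a 4'-benzyloxy-5,7-dimethoxyflavone carrying a triisopropylsilyloxy-alkyne at C6. The free phenol then anchors closure of pyranone ring C, and fluoride and BCl3 unmask the target.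

Key step: step 8

Assumption: the target is drawn without a configuration for the hindered C8(half 1)–C6(half 2) biaryl axis, so every axially chiral compound is planned as the racemate. 3-Ethoxycyclobut-2-en-1-one is taken as a purchased reagent.

Step 1
Reactants: 1 1-(2,6-dihydroxy-4-methoxyphenyl)ethan-1-one; 2 4-(benzyloxy)benzoyl chloride
Product: 3 1-[4-(benzyloxy)phenyl]-3-(2,6-dihydroxy-4-methoxyphenyl)propane-1,3-dione
Conditions: LiN(SiMe3)2 (4.2 equiv), THF, −78 °C → rt; aq. HCl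
Reagents that add atoms: none
Why: Excess amide base deprotonates both phenols and the methyl ketone of 1, and the enolate carbon is acylated by the aroyl chloride (Claisen-type acylation, the diketone stage of a Baker–Venkataraman flavone synthesis) without hydroxyl protection.

Step 2
Reactants: 3 1-[4-(benzyloxy)phenyl]-3-(2,6-dihydroxy-4-methoxyphenyl)propane-1,3-dione
Product: 4 2-[4-(benzyloxy)phenyl]-5-hydroxy-7-methoxychromen-4-one
Conditions: AcOH, H2SO4 (cat.), 95 °C
Reagents that add atoms: none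
Why: Acid-catalysed cyclodehydration of the 2-hydroxyaryl 1,3-diketone closes the pyranone, and because the two phenolic hydroxyls of 3 are equivalent only one flavone can form, while the brief exposure to catalytic acid should spare the aryl benzyl ether.

Step 3
Reactants: 4 2-[4-(benzyloxy)phenyl]-5-hydroxy-7-methoxychromen-4-one
Product: 5 2-[4-(benzyloxy)phenyl]-5-hydroxy-6-iodo-7-methoxychromen-4-one
Conditions: BnMe3N(ICl2) (1.05 equiv), CaCO3, CH2Cl2/MeOH, rt
Reagents that add atoms: benzyltrimethylammonium dichloroiodate, C[N+](C)(C)Cc1ccccc1.Cl[I-]Cl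
Why: Electrophilic aromatic iodination is steered ortho to the free chelated 5-hydroxyl and therefore to C6, whereas a 5,7-dimethoxyflavone would be iodinated at C8, which is why the iodine is introduced before the 5-oxygen is alkylated.

Step 4
Reactants: 5 2-[4-(benzyloxy)phenyl]-5-hydroxy-6-iodo-7-methoxychromen-4-one
Product: 6 2-[4-(benzyloxy)phenyl]-6-iodo-5,7-dimethoxychromen-4-one
Conditions: Me2SO4, K2CO3, acetone, reflux
Reagents that add atoms: dimethyl sulfate, COS(=O)(=O)OC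
Why: Williamson etherification under forcing conditions alkylates the chelated, hindered 5-hydroxyl, which would otherwise cyclise onto the alkyne after coupling, and methyl is the smallest group that can flank the later alkyne.

Step 5
Reactants: 6 2-[4-(benzyloxy)phenyl]-6-iodo-5,7-dimethoxychromen-4-one; 7 ethynyltrimethylsilane
Product: 8 2-[4-(benzyloxy)phenyl]-5,7-dimethoxy-6-[(trimethylsilyl)ethynyl]chromen-4-one
Conditions: Pd(PPh3)2Cl2 (cat.), CuI (cat.), Et3N, DMF, 70 °C, sealed tube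
Reagents that add atoms: none
Why: Sonogashira coupling of the aryl iodide, with moderate heating to overcome the two ortho methoxy groups, installs the two alkyne carbons at C6.

Step 6
Reactants: 8 2-[4-(benzyloxy)phenyl]-5,7-dimethoxy-6-[(trimethylsilyl)ethynyl]chromen-4-one
Product: 9 2-[4-(benzyloxy)phenyl]-6-ethynyl-5,7-dimethoxychromen-4-one
Conditions: K2CO3 (cat.), MeOH/THF, rt
Reagents that add atoms: none
Why: Carbonate-catalysed methanolysis cleaves the C(sp)–Si bond selectively and leaves the flavone and its ethers untouched.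

Step 7
Reactants: 9 2-[4-(benzyloxy)phenyl]-6-ethynyl-5,7-dimethoxychromen-4-one
Product: 12 2-[4-(benzyloxy)phenyl]-5,7-dimethoxy-6-[(triisopropylsilyloxy)ethynyl]chromen-4-one, via lithium acetylide 10 (not isolated), via lithium ynolate 11 (not isolated)
Conditions: LiN(SiMe3)2, THF, −78 °C; LiOOt-Bu (from t-BuOOH and LiN(SiMe3)2), −78 → 0 °C; i-Pr3SiOTf, −78 °C
Reagents that add atoms: tert-butyl hydroperoxide, CC(C)(C)OO; triisopropylsilyl trifluoromethanesulfonate, CC(C)[Si](OS(=O)(=O)C(F)(F)F)(C(C)C)C(C)C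
Why: The non-nucleophilic amide deprotonates only the terminal alkyne, the acetylide takes an oxygen atom from the oxenoid LiOOt-Bu to give the ynolate, and the bulky silyl triflate traps it on oxygen (acetylide oxidation and O-silylation route to siloxyalkynes), the 2-arylpyranone being a poor acceptor for amide and peroxide at low temperature.

Step 8
Reactants: 12 2-[4-(benzyloxy)phenyl]-5,7-dimethoxy-6-[(triisopropylsilyloxy)ethynyl]chromen-4-one; 13 3-ethoxycyclobut-2-en-1-one
Product: 18 6-[4-ethoxy-2-hydroxy-6-(triisopropylsilyloxy)phenyl]-2-[4-(benzyloxy)phenyl]-5,7-dimethoxychromen-4-one (racemic biaryl axis), via vinylketene 14 (not isolated), via vinylcyclobutenone 15 (not isolated), via dienylketene 16 (not isolated), via cyclohexadienone 17 (not isolated)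
Conditions: 13 (1.3 equiv, added in portions), toluene, 100 °C, sealed tube
Reagents that add atoms: none
Why: Heating opens 13 by 4π electrocyclic ring opening to the (1-ethoxyvinyl)ketene 14, which adds [2+2] to the electron-rich triple bond of 12 to give 15; a second 4π opening to 16, 6π electrocyclisation to 17 and tautomerisation should deliver phenol 18. The closest known reaction is the Danheiser benzannulation of cyclobutenones with siloxyalkynes, here with a 3-alkoxycyclobutenone as the less usual partner. Ring A of half 1 is closed by the thermally allowed disrotatory 6π electrocyclisation, which re-forms the C8a–C4a bond after the [2+2] has made C8–C8a and C6–C7. No stereocentre survives: the sp3 centre of 15 is lost on ring opening and the hindered axis of 18 is formed racemic. The one selectivity required is the regiochemistry of the [2+2], and the silyloxy group polarises the alkyne so that its aryl-bearing carbon bonds to the ketene carbonyl carbon, which places the flavonyl group between the free hydroxyl (C8a) and the silyl ether (C7) with the ethoxy group para (C5). Only a small excess of 13 is used so that surplus ketene does not acylate the new phenol.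

Step 9
Reactants: 18 6-[4-ethoxy-2-hydroxy-6-(triisopropylsilyloxy)phenyl]-2-[4-(benzyloxy)phenyl]-5,7-dimethoxychromen-4-one; 19 methyl 3-(4-methoxyphenyl)prop-2-ynoate
Product: 20 methyl 3-{2-[2-(4-benzyloxyphenyl)-5,7-dimethoxy-4-oxochromen-6-yl]-5-ethoxy-3-(triisopropylsilyloxy)phenoxy}-3-(4-methoxyphenyl)prop-2-enoate (E/Z mixture)
Conditions: K2CO3 (0.5 equiv), DMF, 70 °C
Reagents that add atoms: none
Why: The phenoxide of the only free hydroxyl adds in conjugate fashion to the alkynoate (oxa-Michael addition), the anhydrous substoichiometric carbonate should leave the hindered aryl silyl ether in place, and the alkene geometry is of no consequence.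

Step 10
Reactants: 20 methyl 3-{2-[2-(4-benzyloxyphenyl)-5,7-dimethoxy-4-oxochromen-6-yl]-5-ethoxy-3-(triisopropylsilyloxy)phenoxy}-3-(4-methoxyphenyl)prop-2-enoate
Product: 21 3-{2-[2-(4-benzyloxyphenyl)-5,7-dimethoxy-4-oxochromen-6-yl]-5-ethoxy-3-(triisopropylsilyloxy)phenoxy}-3-(4-methoxyphenyl)prop-2-enoic acid (E/Z mixture)
Conditions: Me3SnOH, ClCH2CH2Cl, 80 °C; aq. HCl
Reagents that add atoms: trimethyltin hydroxide, C[Sn](C)(C)O
Why: Me3SnOH cleaves the methyl ester through the tin carboxylate under neutral conditions, which avoids free hydroxide that could remove the aryl silyl ether or displace the aryloxide by addition–elimination.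

Step 11
Reactants: 21 3-{2-[2-(4-benzyloxyphenyl)-5,7-dimethoxy-4-oxochromen-6-yl]-5-ethoxy-3-(triisopropylsilyloxy)phenoxy}-3-(4-methoxyphenyl)prop-2-enoic acid
Product: 23 8-{2-[4-(benzyloxy)phenyl]-5,7-dimethoxy-4-oxochromen-6-yl}-5-ethoxy-2-(4-methoxyphenyl)-7-(triisopropylsilyloxy)chromen-4-one (racemic biaryl axis), via mixed anhydride 22 (not isolated)
Conditions: (CF3CO)2O (1.5 equiv), CH2Cl2, 0 °C → rt
Reagents that add atoms: none
Why: The mixed trifluoroacetic anhydride acylates C4a, the only free position ortho to the vinyl ether oxygen and one activated by the ortho ethoxy and para silyloxy groups (intramolecular Friedel–Crafts acylation), while the acid released equilibrates the alkene isomers so that both funnel into the pyranone.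

Step 12
Reactants: 23 8-{2-[4-(benzyloxy)phenyl]-5,7-dimethoxy-4-oxochromen-6-yl}-5-ethoxy-2-(4-methoxyphenyl)-7-(triisopropylsilyloxy)chromen-4-one
Product: 24 8-{2-[4-(benzyloxy)phenyl]-5,7-dimethoxy-4-oxochromen-6-yl}-5-ethoxy-7-hydroxy-2-(4-methoxyphenyl)chromen-4-one (racemic biaryl axis)
Conditions: Bu4NF, THF, 0 °C; aq. NH4Cl
Reagents that add atoms: none
Why: Fluoride attacks silicon and releases the C7 phenoxide of half 1 (desilylation of an aryl silyl ether) without touching the alkyl and benzyl ethers.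

Step 13
Reactants: 24 8-{2-[4-(benzyloxy)phenyl]-5,7-dimethoxy-4-oxochromen-6-yl}-5-ethoxy-7-hydroxy-2-(4-methoxyphenyl)chromen-4-one
Product: 25 5,7-dihydroxy-8-[5-hydroxy-2-(4-hydroxyphenyl)-7-methoxy-4-oxochromen-6-yl]-2-(4-methoxyphenyl)chromen-4-one (racemic biaryl axis)
Conditions: BCl3 (excess), C6HMe5, CH2Cl2, −78 °C → rt; MeOH
Reagents that add atoms: none
Why: BCl3 chelated between each C4 carbonyl and its peri 5-alkoxy oxygen should dealkylate the 5-methoxy group of half 2 and the 5-ethoxy group of half 1 and ionise the benzyl ether (pentamethylbenzene traps the benzyl cation), while the unchelated 7-methoxy and 4'-methoxy groups are expected to survive at this temperature (chelation-controlled Lewis acid ether cleavage).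

Compound list
1 | 1-(2,6-dihydroxy-4-methoxyphenyl)ethan-1-one | CC(=O)c1c(O)cc(OC)cc1O | starting material
2 | 4-(benzyloxy)benzoyl chloride | O=C(Cl)c1ccc(OCc2ccccc2)cc1 | starting material
3 | 1-[4-(benzyloxy)phenyl]-3-(2,6-dihydroxy-4-methoxyphenyl)propane-1,3-dione | COc1cc(O)c(C(=O)CC(=O)c2ccc(OCc3ccccc3)cc2)c(O)c1 | intermediate
4 | 2-[4-(benzyloxy)phenyl]-5-hydroxy-7-methoxychromen-4-one | COc1cc(O)c2c(=O)cc(-c3ccc(OCc4ccccc4)cc3)oc2c1 | intermediate
5 | 2-[4-(benzyloxy)phenyl]-5-hydroxy-6-iodo-7-methoxychromen-4-one | COc1cc2oc(-c3ccc(OCc4ccccc4)cc3)cc(=O)c2c(O)c1I | intermediate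
6 | 2-[4-(benzyloxy)phenyl]-6-iodo-5,7-dimethoxychromen-4-one | COc1cc2oc(-c3ccc(OCc4ccccc4)cc3)cc(=O)c2c(OC)c1I | intermediate
7 | ethynyltrimethylsilane | C#C[Si](C)(C)C | starting material
8 | 2-[4-(benzyloxy)phenyl]-5,7-dimethoxy-6-[(trimethylsilyl)ethynyl]chromen-4-one | COc1cc2oc(-c3ccc(OCc4ccccc4)cc3)cc(=O)c2c(OC)c1C#C[Si](C)(C)C | intermediate
9 | 2-[4-(benzyloxy)phenyl]-6-ethynyl-5,7-dimethoxychromen-4-one | COc1cc2oc(-c3ccc(OCc4ccccc4)cc3)cc(=O)c2c(OC)c1C#C | intermediate
10 | lithium acetylide of 9 | COc1cc2oc(-c3ccc(OCc4ccccc4)cc3)cc(=O)c2c(OC)c1C#[C-].[Li+] | intermediate (not isolated)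
11 | lithium 2-{2-[4-(benzyloxy)phenyl]-5,7-dimethoxy-4-oxochromen-6-yl}ethynolate | COc1cc2oc(-c3ccc(OCc4ccccc4)cc3)cc(=O)c2c(OC)c1C#C[O-].[Li+] | intermediate (not isolated)
12 | 2-[4-(benzyloxy)phenyl]-5,7-dimethoxy-6-[(triisopropylsilyloxy)ethynyl]chromen-4-one | CC(C)[Si](OC#Cc1c(OC)cc2oc(-c3ccc(OCc4ccccc4)cc3)cc(=O)c2c1OC)(C(C)C)C(C)C | intermediate
13 | 3-ethoxycyclobut-2-en-1-one | CCOC1=CC(=O)C1 | starting material
14 | 3-ethoxybuta-1,3-dien-1-one, the (1-ethoxyvinyl)ketene | CCOC(=C)C=C=O | intermediate (not isolated)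
15 | 2-{2-[4-(benzyloxy)phenyl]-5,7-dimethoxy-4-oxochromen-6-yl}-4-(1-ethoxyethenyl)-3-(triisopropylsilyloxy)cyclobut-2-en-1-one (racemic) | CCOC(=C)C1C(=O)C(-c2c(OC)cc3oc(-c4ccc(OCc5ccccc5)cc4)cc(=O)c3c2OC)=C1O[Si](C(C)C)(C(C)C)C(C)C | intermediate (not isolated)
16 | 2-{2-[4-(benzyloxy)phenyl]-5,7-dimethoxy-4-oxochromen-6-yl}-5-ethoxy-3-(triisopropylsilyloxy)hexa-1,3,5-trien-1-one, ketene carbon and 1-ethoxyvinyl group cis across C3=C4 | CCOC(=C)/C=C(O[Si](C(C)C)(C(C)C)C(C)C)\C(=C=O)c1c(OC)cc2oc(-c3ccc(OCc4ccccc4)cc3)cc(=O)c2c1OC | intermediate (not isolated)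
17 | 2-{2-[4-(benzyloxy)phenyl]-5,7-dimethoxy-4-oxochromen-6-yl}-5-ethoxy-3-(triisopropylsilyloxy)cyclohexa-2,4-dien-1-one | CCOC1=CC(O[Si](C(C)C)(C(C)C)C(C)C)=C(-c2c(OC)cc3oc(-c4ccc(OCc5ccccc5)cc4)cc(=O)c3c2OC)C(=O)C1 | intermediate (not isolated)
18 | 6-[4-ethoxy-2-hydroxy-6-(triisopropylsilyloxy)phenyl]-2-[4-(benzyloxy)phenyl]-5,7-dimethoxychromen-4-one (racemic biaryl axis) | CCOc1cc(O)c(-c2c(OC)cc3oc(-c4ccc(OCc5ccccc5)cc4)cc(=O)c3c2OC)c(O[Si](C(C)C)(C(C)C)C(C)C)c1 | intermediate
19 | methyl 3-(4-methoxyphenyl)prop-2-ynoate | COC(=O)C#Cc1ccc(OC)cc1 | starting material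
20 | methyl 3-{2-[2-(4-benzyloxyphenyl)-5,7-dimethoxy-4-oxochromen-6-yl]-5-ethoxy-3-(triisopropylsilyloxy)phenoxy}-3-(4-methoxyphenyl)prop-2-enoate (E/Z mixture) | CCOc1cc(OC(=CC(=O)OC)c2ccc(OC)cc2)c(-c2c(OC)cc3oc(-c4ccc(OCc5ccccc5)cc4)cc(=O)c3c2OC)c(O[Si](C(C)C)(C(C)C)C(C)C)c1 | intermediate
21 | 3-{2-[2-(4-benzyloxyphenyl)-5,7-dimethoxy-4-oxochromen-6-yl]-5-ethoxy-3-(triisopropylsilyloxy)phenoxy}-3-(4-methoxyphenyl)prop-2-enoic acid (E/Z mixture) | CCOc1cc(OC(=CC(=O)O)c2ccc(OC)cc2)c(-c2c(OC)cc3oc(-c4ccc(OCc5ccccc5)cc4)cc(=O)c3c2OC)c(O[Si](C(C)C)(C(C)C)C(C)C)c1 | intermediate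
22 | mixed anhydride of 21 with trifluoroacetic acid | CCOc1cc(OC(=CC(=O)OC(=O)C(F)(F)F)c2ccc(OC)cc2)c(-c2c(OC)cc3oc(-c4ccc(OCc5ccccc5)cc4)cc(=O)c3c2OC)c(O[Si](C(C)C)(C(C)C)C(C)C)c1 | intermediate (not isolated)
23 | 8-{2-[4-(benzyloxy)phenyl]-5,7-dimethoxy-4-oxochromen-6-yl}-5-ethoxy-2-(4-methoxyphenyl)-7-(triisopropylsilyloxy)chromen-4-one (racemic biaryl axis) | CCOc1cc(O[Si](C(C)C)(C(C)C)C(C)C)c(-c2c(OC)cc3oc(-c4ccc(OCc5ccccc5)cc4)cc(=O)c3c2OC)c2oc(-c3ccc(OC)cc3)cc(=O)c12 | intermediate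
24 | 8-{2-[4-(benzyloxy)phenyl]-5,7-dimethoxy-4-oxochromen-6-yl}-5-ethoxy-7-hydroxy-2-(4-methoxyphenyl)chromen-4-one (racemic biaryl axis) | CCOc1cc(O)c(-c2c(OC)cc3oc(-c4ccc(OCc5ccccc5)cc4)cc(=O)c3c2OC)c2oc(-c3ccc(OC)cc3)cc(=O)c12 | intermediate
25 | 5,7-dihydroxy-8-[5-hydroxy-2-(4-hydroxyphenyl)-7-methoxy-4-oxochromen-6-yl]-2-(4-methoxyphenyl)chromen-4-one (racemic biaryl axis) | COc1ccc(-c2cc(=O)c3c(O)cc(O)c(-c4c(OC)cc5oc(-c6ccc(O)cc6)cc(=O)c5c4O)c3o2)cc1 | target

Total step count: 13. Longest linear sequence: 13 steps (1 to 25); compounds 2, 7, 13 and 19 are purchased.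

Steps most likely to fail

Step 8. The [2+2] cycloaddition has to occur at an alkyne carbon flanked by two ortho methoxy groups, so the transient ketene may be diverted into self-condensation or into acylation of the product phenol, and the donor-stabilised cyclobutenone may open only sluggishly. The fallback sets out from iodide 6 and comes back at 18 by bringing ring A in intact through cross-coupling. Phloroglucinol would be mono-etherified (EtOH, HCl) to 5-ethoxybenzene-1,3-diol F1 and protected (MeOCH2Cl, i-Pr2NEt) as 1-ethoxy-3,5-bis(methoxymethoxy)benzene F2. Directed lithiation between the two acetal oxygens (n-BuLi, THF, 0 °C) and a B(OMe)3 quench should give [4-ethoxy-2,6-bis(methoxymethoxy)phenyl]boronic acid F3. Suzuki–Miyaura coupling of F3 with 6 (Pd(OAc)2, SPhos, K3PO4, toluene/water, 100 °C) should give 2-[4-(benzyloxy)phenyl]-6-[4-ethoxy-2,6-bis(methoxymethoxy)phenyl]-5,7-dimethoxychromen-4-one F4. Acetal cleavage (HCl, MeOH, 50 °C) would then give 2-[4-(benzyloxy)phenyl]-6-(4-ethoxy-2,6-dihydroxyphenyl)-5,7-dimethoxychromen-4-one F5, and monosilylation (i-Pr3SiCl, 1 equiv, imidazole, DMF) leads to 18. The two hydroxyls of F5 are enantiotopic, so silylation of either gives the same racemic 18.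

Step 7. The acetylide, the ynolate or the peroxide may attack the pyranone (ring opening or epoxidation), and the ynolate may be silylated on carbon instead of oxygen. The fallback sets out from iodide 6 and comes back at 12 without any organolithium or peroxide. Hydroxycarbonylation of 6 (Pd(OAc)2, Xantphos, CO, Et3N, aqueous DMF) should give 2-[4-(benzyloxy)phenyl]-5,7-dimethoxy-4-oxochromene-6-carboxylic acid F6. Oxalyl chloride with catalytic DMF converts it into 2-[4-(benzyloxy)phenyl]-5,7-dimethoxy-4-oxochromene-6-carbonyl chloride F7, and Me3SiCHN2 into 2-[4-(benzyloxy)phenyl]-6-(diazoacetyl)-5,7-dimethoxychromen-4-one F8. C-Silylation (i-Pr3SiOTf, i-Pr2NEt, Et2O, 0 °C) would give 2-[4-(benzyloxy)phenyl]-6-[diazo(triisopropylsilyl)acetyl]-5,7-dimethoxychromen-4-one F9. Decomposition of F9 with catalytic CuOTf in benzene is expected to give 12 by loss of N2, a 1,3 carbon-to-oxygen silyl shift in the acyl(silyl)carbene and a 1,2-aryl shift, a known route to 1-aryl-2-silyloxyalkynes.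

Step 9. Conjugate addition of the hindered phenoxide to a donor-substituted alkynoate may be slow, and prolonged heating with base may strip the silyl group and allow double addition. The fallback sets out from 18 and comes back at 23 by making the C4a–C4 bond first. Magnesium-mediated formylation (MgCl2, Et3N, paraformaldehyde, MeCN, reflux), which is specific for the position ortho to the free hydroxyl, should give 3-{2-[4-(benzyloxy)phenyl]-5,7-dimethoxy-4-oxochromen-6-yl}-6-ethoxy-2-hydroxy-4-(triisopropylsilyloxy)benzaldehyde F10. Addition of lithium (4-methoxyphenyl)acetylide (from 4-ethynylanisole and LiN(SiMe3)2, THF, −78 °C) would give the propargylic alcohol 2-[4-(benzyloxy)phenyl]-6-{4-ethoxy-2-hydroxy-3-[1-hydroxy-3-(4-methoxyphenyl)prop-2-ynyl]-6-(triisopropylsilyloxy)phenyl}-5,7-dimethoxychromen-4-one F11 as a diastereomer mixture. MnO2 in CH2Cl2 oxidises it to the ynone 2-[4-(benzyloxy)phenyl]-6-{4-ethoxy-2-hydroxy-3-[3-(4-methoxyphenyl)prop-2-ynoyl]-6-(triisopropylsilyloxy)phenyl}-5,7-dimethoxychromen-4-one F12. Et2NH in EtOH at 60 °C should then close the pyranone 6-endo through the enaminone, which avoids the 5-exo aurone, and give 23.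

Further compounds
F1 | step 8 | 5-ethoxybenzene-1,3-diol | CCOc1cc(O)cc(O)c1
F2 | step 8 | 1-ethoxy-3,5-bis(methoxymethoxy)benzene | CCOc1cc(OCOC)cc(OCOC)c1
F3 | step 8 | [4-ethoxy-2,6-bis(methoxymethoxy)phenyl]boronic acid | CCOc1cc(OCOC)c(B(O)O)c(OCOC)c1
F4 | step 8 | 2-[4-(benzyloxy)phenyl]-6-[4-ethoxy-2,6-bis(methoxymethoxy)phenyl]-5,7-dimethoxychromen-4-one | CCOc1cc(OCOC)c(-c2c(OC)cc3oc(-c4ccc(OCc5ccccc5)cc4)cc(=O)c3c2OC)c(OCOC)c1
F5 | step 8 | 2-[4-(benzyloxy)phenyl]-6-(4-ethoxy-2,6-dihydroxyphenyl)-5,7-dimethoxychromen-4-one | CCOc1cc(O)c(-c2c(OC)cc3oc(-c4ccc(OCc5ccccc5)cc4)cc(=O)c3c2OC)c(O)c1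
F6 | step 7 | 2-[4-(benzyloxy)phenyl]-5,7-dimethoxy-4-oxochromene-6-carboxylic acid | COc1cc2oc(-c3ccc(OCc4ccccc4)cc3)cc(=O)c2c(OC)c1C(=O)O
F7 | step 7 | 2-[4-(benzyloxy)phenyl]-5,7-dimethoxy-4-oxochromene-6-carbonyl chloride | COc1cc2oc(-c3ccc(OCc4ccccc4)cc3)cc(=O)c2c(OC)c1C(=O)Cl
F8 | step 7 | 2-[4-(benzyloxy)phenyl]-6-(diazoacetyl)-5,7-dimethoxychromen-4-one | COc1cc2oc(-c3ccc(OCc4ccccc4)cc3)cc(=O)c2c(OC)c1C(=O)C=[N+]=[N-]
F9 | step 7 | 2-[4-(benzyloxy)phenyl]-6-[diazo(triisopropylsilyl)acetyl]-5,7-dimethoxychromen-4-one | COc1cc2oc(-c3ccc(OCc4ccccc4)cc3)cc(=O)c2c(OC)c1C(=O)C(=[N+]=[N-])[Si](C(C)C)(C(C)C)C(C)C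
F10 | step 9 | 3-{2-[4-(benzyloxy)phenyl]-5,7-dimethoxy-4-oxochromen-6-yl}-6-ethoxy-2-hydroxy-4-(triisopropylsilyloxy)benzaldehyde | CCOc1cc(O[Si](C(C)C)(C(C)C)C(C)C)c(-c2c(OC)cc3oc(-c4ccc(OCc5ccccc5)cc4)cc(=O)c3c2OC)c(O)c1C=O
F11 | step 9 | 2-[4-(benzyloxy)phenyl]-6-{4-ethoxy-2-hydroxy-3-[1-hydroxy-3-(4-methoxyphenyl)prop-2-ynyl]-6-(triisopropylsilyloxy)phenyl}-5,7-dimethoxychromen-4-one (diastereomer mixture) | CCOc1cc(O[Si](C(C)C)(C(C)C)C(C)C)c(-c2c(OC)cc3oc(-c4ccc(OCc5ccccc5)cc4)cc(=O)c3c2OC)c(O)c1C(O)C#Cc1ccc(OC)cc1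
F12 | step 9 | 2-[4-(benzyloxy)phenyl]-6-{4-ethoxy-2-hydroxy-3-[3-(4-methoxyphenyl)prop-2-ynoyl]-6-(triisopropylsilyloxy)phenyl}-5,7-dimethoxychromen-4-one | CCOc1cc(O[Si](C(C)C)(C(C)C)C(C)C)c(-c2c(OC)cc3oc(-c4ccc(OCc5ccccc5)cc4)cc(=O)c3c2OC)c(O)c1C(=O)C#Cc1ccc(OC)cc1
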